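**Strategy.** Everything rests on cutting the quinone between C1 and C6. C5–H and C6, which carries the branched 1-methylidene side chain, are read as the two carbons of an alkyne. C1–C4, with OMe on C2 and Me on C3, are read as a four-membered ring grown from dimethyl squarate. Heating the 4-alkynyl-4-hydroxy-2-methoxy-3-methylcyclobutenone opens it to an enynyl ketene that closes the six-membered quinone ring at its final oxidation level; the substituent pattern is dictated by the order of additions to the squarate. The precursor is this cyclobutenone bearing the complete (S)-configured, silyl-protected side chain as a conjugated enyne on the carbinol carbon. Deprotection and angeloylation finish the synthesis.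

Key step: step 9

Remark: the ring carbinol carbon created in step 7 is formed as both epimers (compounds 13–17); this is immaterial because it becomes the sp2 carbon C4 of the quinone.

**Route**

Step 1
Reactants: 1 acrolein
Product: 3 2-bromoacrolein (2-bromoprop-2-enal), via 2,3-dibromopropanal 2 (not isolated)
Conditions: Br2, CH2Cl2, −78 → 0 °C; then Et3N, 0 °C; used fresh as a solution
Reagents that add atoms: bromine, BrBr
Why: Bromination of the enal C=C followed by amine-induced dehydrobromination of the acidic α-position (bromination–elimination) is the standard way to make this aldehyde.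

Step 2
Reactants: 3 2-bromoacrolein
Product: 5 (S)-2-bromohexa-1,5-dien-3-ol, via diisopinocampheylborinate 4 (not isolated)
Conditions: (−)-Ipc2BOMe [from (+)-α-pinene], allylMgBr, Et2O, 0 °C → rt; then 3, −78 °C; NaOH, 30% H2O2, 0 °C → rt
Reagents that add atoms: allylmagnesium bromide, C=CC[Mg]Br, whose allyl group is delivered through (−)-B-allyldiisopinocampheylborane, C=CCB([C@@H]1C[C@@H]2C[C@H]([C@H]1C)C2(C)C)[C@@H]1C[C@@H]2C[C@H]([C@H]1C)C2(C)C
Why: In this Brown asymmetric allylboration the chair six-membered transition state of the (+)-α-pinene-derived reagent delivers allyl to the Si face of the aldehyde, which sets the carbinol as (S) because the 1-bromovinyl group outranks allyl.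

Step 3
Reactants: 5 (S)-2-bromohexa-1,5-dien-3-ol
Product: 6 (S)-[(2-bromohexa-1,5-dien-3-yl)oxy](tert-butyl)dimethylsilane
Conditions: TBSCl, imidazole, DMF, rt
Reagents that add atoms: tert-butyldimethylsilyl chloride, CC(C)(C)[Si](C)(C)Cl
Why: Imidazole-promoted O-silylation of a secondary alcohol is routine and gives an ether that withstands the organolithium, palladium and thermal steps ahead.

Step 4
Reactants: 6 (S)-[(2-bromohexa-1,5-dien-3-yl)oxy](tert-butyl)dimethylsilane
Product: 7 (S)-[(2-bromo-6-methylhepta-1,5-dien-3-yl)oxy](tert-butyl)dimethylsilane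
Conditions: Grubbs II (3 mol%), 2-methyl-2-butene/CH2Cl2, 40 °C, sealed
Reagents that add atoms: 2-methyl-2-butene, CC=C(C)C
Why: Olefin cross-metathesis with excess 2-methyl-2-butene converts the monosubstituted alkene into the prenyl terminus with loss of propene, while the hindered, electron-poor 1,1-disubstituted vinyl bromide stays out of the catalytic cycle.

Step 5
Reactants: 7 (S)-[(2-bromo-6-methylhepta-1,5-dien-3-yl)oxy](tert-butyl)dimethylsilane; 8 trimethylsilylacetylene
Product: 9 (S)-tert-butyldimethyl{[7-methyl-3-methylidene-1-(trimethylsilyl)oct-6-en-1-yn-4-yl]oxy}silane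
Conditions: Pd(PPh3)2Cl2 (5 mol%), CuI (10 mol%), Et3N, THF, 50 °C
Reagents that add atoms: none
Why: Sonogashira coupling of a 2-bromo-1-alkene with a terminal alkyne builds the cross-conjugated enyne without touching the silyl ether or the trisubstituted alkene.

Step 6
Reactants: 9 (S)-tert-butyldimethyl{[7-methyl-3-methylidene-1-(trimethylsilyl)oct-6-en-1-yn-4-yl]oxy}silane
Product: 10 (S)-tert-butyldimethyl[(7-methyl-3-methylideneoct-6-en-1-yn-4-yl)oxy]silane
Conditions: K2CO3, MeOH, rt
Reagents that add atoms: none
Why: Base-mediated methanolysis cleaves the C(sp)–Si bond selectively (protodesilylation), and the secondary TBS ether is inert to these conditions.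

Step 7
Reactants: 10 (S)-tert-butyldimethyl[(7-methyl-3-methylideneoct-6-en-1-yn-4-yl)oxy]silane; 11 dimethyl squarate
Product: 14 4-[(4S)-4-(tert-butyldimethylsilyloxy)-7-methyl-3-methylideneoct-6-en-1-yn-1-yl]-2,3-dimethoxy-4-(trimethylsilyloxy)cyclobut-2-en-1-one (both epimers at the ring carbinol carbon), via lithium acetylide 12 (not isolated), via lithium alkoxide 13 (not isolated)
Conditions: n-BuLi, THF, −78 °C; cannulated into 11, THF, −78 °C; TMSCl, −78 → 0 °C
Reagents that add atoms: chlorotrimethylsilane, C[Si](C)(C)Cl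
Why: 1,2-Addition of a lithium acetylide to one of the two equivalent squarate carbonyls stops at mono-addition because the remaining carbonyl is a vinylogous ester; trapping the alkoxide as its TMS ether marks this carbon as the one that must not ionise later, and the new ring stereocentre is uncontrolled but is destroyed in step 9.

Step 8
Reactants: 14 4-[(4S)-4-(tert-butyldimethylsilyloxy)-7-methyl-3-methylideneoct-6-en-1-yn-1-yl]-2,3-dimethoxy-4-(trimethylsilyloxy)cyclobut-2-en-1-one
Product: 17 4-[(4S)-4-(tert-butyldimethylsilyloxy)-7-methyl-3-methylideneoct-6-en-1-yn-1-yl]-4-hydroxy-2-methoxy-3-methylcyclobut-2-en-1-one, via lithium cyclobutenolate 15 (not isolated), via silyl-protected cyclobutenone 16 (not isolated)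
Conditions: MeLi, THF, −78 °C; quenched cold into 0.5 M aq. HCl/THF, 0 °C
Reagents that add atoms: methyllithium, [Li]C; water, O
Why: This is a Stork–Danheiser-type carbonyl transposition in which 1,2-addition of MeLi to the vinylogous ester carbonyl gives a tertiary allylic carbinol that alone can ionise under mild acid (the alkynyl carbinol is silyl-capped), water then adds at the methoxy-stabilised terminus of the cation and methanol is lost so that the new carbonyl sits between the retained OMe carbon and the alkynyl carbinol, and the same dilute acid hydrolyses the labile tertiary TMS ether but not the secondary TBS ether.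

Step 9
Reactants: 17 4-[(4S)-4-(tert-butyldimethylsilyloxy)-7-methyl-3-methylideneoct-6-en-1-yn-1-yl]-4-hydroxy-2-methoxy-3-methylcyclobut-2-en-1-one
Product: 20 6-[(S)-3-(tert-butyldimethylsilyloxy)-6-methylhepta-1,5-dien-2-yl]-2-methoxy-3-methyl-1,4-benzoquinone, via enynyl ketene 18 (not isolated), via ring diradical 19 (not isolated)
Conditions: toluene (0.01 M, degassed), 110 °C
Reagents that add atoms: none
Why: Thermal conrotatory 4π opening of the cyclobutenone, with the hydroxyl turning outward and the alkynyl group inward, gives ketene 18 in which the ketene carbon lies next to the far alkyne carbon (alkynyl cis to the ketene unit, E by CIP). Bonding between these two carbons closes the six-membered ring (6-endo with respect to the alkyne) to the aromatic diradical 19, a phenoxyl radical with a σ-radical at C5, and transfer of the hydroxyl hydrogen to C5 gives the quinone directly; this is the known thermal ring expansion of 4-alkynyl-4-hydroxycyclobutenones to 1,4-benzoquinones. The substitution is fixed beforehand, since the ketene carbon becomes C1 beside C2–OMe, the carbinol carbon becomes C4 beside C3–Me, and the alkyne carbons become C5–H and C6 with the side chain. No stereocentre is formed, and the (S)-silyloxy carbon, the skipped diene and the silyl ether are spectators under neutral conditions. The selectivity needed is six- over five-membered closure, because attack on the near alkyne carbon would lead to an alkylidene cyclopentenedione; the free hydroxyl as an immediate hydrogen donor, the carbon (not aryl, silyl or alkoxy) substituent on the alkyne and the aromaticity gained in 19 favour the six-membered path. The alkenyl group on the alkyne could stabilise the exocyclic vinyl radical of the five-membered path and is the accepted risk, while high dilution protects the vinyl quinone from bimolecular decay.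

Step 10
Reactants: 20 6-[(S)-3-(tert-butyldimethylsilyloxy)-6-methylhepta-1,5-dien-2-yl]-2-methoxy-3-methyl-1,4-benzoquinone
Product: 21 6-[(S)-3-hydroxy-6-methylhepta-1,5-dien-2-yl]-2-methoxy-3-methyl-1,4-benzoquinone
Conditions: 48% aq. HF, MeCN, 0 °C → rt (plastic vessel)
Reagents that add atoms: none
Why: Fluoride-driven Si–O cleavage under acidic, non-nucleophilic conditions removes the TBS group without exposing the electrophilic vinyl quinone to base or amine, and the C–O bond of the stereocentre is not broken.

Step 11
Reactants: 22 angelic acid [(Z)-2-methylbut-2-enoic acid]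
Product: 23 (Z)-2-methylbut-2-enoic 2,4,6-trichlorobenzoic anhydride
Conditions: 2,4,6-trichlorobenzoyl chloride, Et3N, toluene, rt; filtered, used as solution
Reagents that add atoms: 2,4,6-trichlorobenzoyl chloride, O=C(Cl)c1c(Cl)cc(Cl)cc1Cl
Why: Yamaguchi-type formation of the mixed anhydride from the carboxylate proceeds at room temperature without a nucleophilic catalyst, so the Z-alkene is not isomerised.

Step 12
Reactants: 21 6-[(S)-3-hydroxy-6-methylhepta-1,5-dien-2-yl]-2-methoxy-3-methyl-1,4-benzoquinone; 23 (Z)-2-methylbut-2-enoic 2,4,6-trichlorobenzoic anhydride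
Product: 24 (S)-2-(5-methoxy-4-methyl-3,6-dioxocyclohexa-1,4-dien-1-yl)-6-methylhepta-1,5-dien-3-yl (Z)-2-methylbut-2-enoate (CNP0232608.2)
Conditions: 23 (excess), toluene, 75 °C, dark
Reagents that add atoms: none
Why: Thermal acyl transfer from the mixed anhydride (stereoconservative angeloylation without base or DMAP) occurs at the angeloyl carbonyl because the trichlorobenzoyl carbonyl is shielded by two ortho chlorines, and the absence of nucleophilic catalysts avoids the addition–elimination that turns angelates into tiglates; acylation at oxygen keeps the (S) configuration.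

**Compound list**

1 | acrolein (prop-2-enal) | C=CC=O | starting material
2 | 2,3-dibromopropanal (racemic) | O=CC(Br)CBr | intermediate
3 | 2-bromoacrolein (2-bromoprop-2-enal) | C=C(Br)C=O | intermediate
4 | (S)-2-bromohexa-1,5-dien-3-yl diisopinocampheylborinate (Ipc groups from (+)-α-pinene) | C=C(Br)[C@H](CC=C)OB([C@@H]1C[C@@H]2C[C@H]([C@H]1C)C2(C)C)[C@@H]1C[C@@H]2C[C@H]([C@H]1C)C2(C)C | intermediate
5 | (S)-2-bromohexa-1,5-dien-3-ol | C=C(Br)[C@H](CC=C)O | intermediate
6 | (S)-[(2-bromohexa-1,5-dien-3-yl)oxy](tert-butyl)dimethylsilane | C=C(Br)[C@H](CC=C)O[Si](C)(C)C(C)(C)C | intermediate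
7 | (S)-[(2-bromo-6-methylhepta-1,5-dien-3-yl)oxy](tert-butyl)dimethylsilane | C=C(Br)[C@H](CC=C(C)C)O[Si](C)(C)C(C)(C)C | intermediate
8 | trimethylsilylacetylene | C#C[Si](C)(C)C | starting material
9 | (S)-tert-butyldimethyl{[7-methyl-3-methylidene-1-(trimethylsilyl)oct-6-en-1-yn-4-yl]oxy}silane | C=C(C#C[Si](C)(C)C)[C@H](CC=C(C)C)O[Si](C)(C)C(C)(C)C | intermediate
10 | (S)-tert-butyldimethyl[(7-methyl-3-methylideneoct-6-en-1-yn-4-yl)oxy]silane | C#CC(=C)[C@H](CC=C(C)C)O[Si](C)(C)C(C)(C)C | intermediate
11 | dimethyl squarate (3,4-dimethoxycyclobut-3-ene-1,2-dione) | COC1=C(OC)C(=O)C1=O | starting material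
12 | lithium acetylide of 10 | [Li]C#CC(=C)[C@H](CC=C(C)C)O[Si](C)(C)C(C)(C)C | intermediate
13 | lithium 1-[(4S)-4-(tert-butyldimethylsilyloxy)-7-methyl-3-methylideneoct-6-en-1-yn-1-yl]-2,3-dimethoxy-4-oxocyclobut-2-en-1-olate (both ring epimers) | COC1=C(OC)C(O[Li])(C#CC(=C)[C@H](CC=C(C)C)O[Si](C)(C)C(C)(C)C)C1=O | intermediate
14 | 4-[(4S)-4-(tert-butyldimethylsilyloxy)-7-methyl-3-methylideneoct-6-en-1-yn-1-yl]-2,3-dimethoxy-4-(trimethylsilyloxy)cyclobut-2-en-1-one (both ring epimers) | COC1=C(OC)C(O[Si](C)(C)C)(C#CC(=C)[C@H](CC=C(C)C)O[Si](C)(C)C(C)(C)C)C1=O | intermediate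
15 | lithium 4-[(4S)-4-(tert-butyldimethylsilyloxy)-7-methyl-3-methylideneoct-6-en-1-yn-1-yl]-2,3-dimethoxy-1-methyl-4-(trimethylsilyloxy)cyclobut-2-en-1-olate (diastereomer mixture) | COC1=C(OC)C(O[Si](C)(C)C)(C#CC(=C)[C@H](CC=C(C)C)O[Si](C)(C)C(C)(C)C)C1(C)O[Li] | intermediate
16 | 4-[(4S)-4-(tert-butyldimethylsilyloxy)-7-methyl-3-methylideneoct-6-en-1-yn-1-yl]-2-methoxy-3-methyl-4-(trimethylsilyloxy)cyclobut-2-en-1-one (both ring epimers) | COC1=C(C)C(O[Si](C)(C)C)(C#CC(=C)[C@H](CC=C(C)C)O[Si](C)(C)C(C)(C)C)C1=O | intermediate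
17 | 4-[(4S)-4-(tert-butyldimethylsilyloxy)-7-methyl-3-methylideneoct-6-en-1-yn-1-yl]-4-hydroxy-2-methoxy-3-methylcyclobut-2-en-1-one (both ring epimers) | COC1=C(C)C(O)(C#CC(=C)[C@H](CC=C(C)C)O[Si](C)(C)C(C)(C)C)C1=O | intermediate
18 | (3E,8S)-8-(tert-butyldimethylsilyloxy)-4-hydroxy-2-methoxy-3,11-dimethyl-7-methylidenedodeca-1,3,10-trien-5-yn-1-one (enynyl ketene, alkynyl cis to the ketene carbon) | COC(=C=O)/C(C)=C(O)\C#CC(=C)[C@H](CC=C(C)C)O[Si](C)(C)C(C)(C)C | intermediate
19 | ring diradical: 4-hydroxy-2-methoxy-3-methyl-6-[(S)-3-(tert-butyldimethylsilyloxy)-6-methylhepta-1,5-dien-2-yl]phenoxyl with a σ-radical at C5 | [O]c1c(OC)c(C)c(O)[c]c1C(=C)[C@H](CC=C(C)C)O[Si](C)(C)C(C)(C)C | intermediate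
20 | 6-[(S)-3-(tert-butyldimethylsilyloxy)-6-methylhepta-1,5-dien-2-yl]-2-methoxy-3-methyl-1,4-benzoquinone | C=C(C1=CC(=O)C(C)=C(OC)C1=O)[C@H](CC=C(C)C)O[Si](C)(C)C(C)(C)C | intermediate
21 | 6-[(S)-3-hydroxy-6-methylhepta-1,5-dien-2-yl]-2-methoxy-3-methyl-1,4-benzoquinone | C=C(C1=CC(=O)C(C)=C(OC)C1=O)[C@H](CC=C(C)C)O | intermediate
22 | angelic acid [(Z)-2-methylbut-2-enoic acid] | C/C=C(/C)C(=O)O | starting material
23 | (Z)-2-methylbut-2-enoic 2,4,6-trichlorobenzoic anhydride | C/C=C(/C)C(=O)OC(=O)c1c(Cl)cc(Cl)cc1Cl | intermediate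
24 | (S)-2-(5-methoxy-4-methyl-3,6-dioxocyclohexa-1,4-dien-1-yl)-6-methylhepta-1,5-dien-3-yl (Z)-2-methylbut-2-enoate | C=C(C1=CC(=O)C(C)=C(OC)C1=O)[C@H](CC=C(C)C)OC(=O)/C(C)=C\C | target

**Step count and risks**

Total step count: 12. Longest linear sequence: 11 (steps 1–10 and 12; step 11 is a one-step branch).

Steps most likely to fail:

1. Step 9. After ring opening the ketene carbon may bond to the near alkyne carbon, because the exocyclic vinyl radical formed in that mode is conjugated with the adjacent methylidene group; this five-membered closure diverts material away from the quinone, and the vinyl quinone may also decay bimolecularly on prolonged heating. The fallback replaces the diradical closure by a 6π electrocyclisation of a dienyl ketene, which has no five-membered alternative. It sets out from 10: hydrozirconation with Cp2Zr(H)Cl and iodinolysis should give the (E)-dienyl iodide tert-butyl{[(1E,4S)-1-iodo-7-methyl-3-methylideneocta-1,6-dien-4-yl]oxy}dimethylsilane F1. Iodine–lithium exchange with t-BuLi at −78 °C gives the dienyllithium F2, which is added to 11 and silylated in the flask to the 4-dienyl-2,3-dimethoxy-4-(trimethylsilyloxy)cyclobutenone F3. Methyllithium addition and dilute-acid transposition, as in step 8, give the 4-dienyl-4-hydroxy-2-methoxy-3-methylcyclobutenone F4. Heating in toluene should lead by ring opening, electrocyclisation and tautomerisation to the hydroquinone F5, and oxidation with Ag2O comes back to the route at 20.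

2. Step 8. Migration of the trimethylsilyl group between the two vicinal oxygens at the alkoxide stage, or conjugate addition of methyllithium, would blur which carbinol ionises; over-long acid exposure could push the product on towards a cyclobutenedione or loosen the secondary silyl ether. The fallback reverses the order of the two nucleophiles and masks the more electrophilic carbonyl as a ketal, so that the acetylide has only one carbonyl to attack. It sets out from 11: methyllithium at −78 °C gives 4-hydroxy-2,3-dimethoxy-4-methylcyclobut-2-en-1-one F6. Ionisation with trifluoroacetic anhydride and capture by dry methanol gives the monoketal 3,4,4-trimethoxy-2-methylcyclobut-2-en-1-one F7. The lithium acetylide 12 adds to its single carbonyl and the alkoxide is capped with TMSCl to give the silyl-protected ketal adduct F8. Mild aqueous acid then removes the ketal and the trimethylsilyl group and comes back to the route at 17.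

3. Step 12. Acyl transfer to the hindered allylic alcohol may be slow, so that the vinyl quinone decays or oligomerises during long heating, and the angeloyl unit may drift towards the E-isomer. The fallback builds the Z-ester before the quinone exists and makes the ring expansion the last step. It sets out from 17: aqueous HF in MeCN removes the TBS group to give the diol 4-hydroxy-4-[(4S)-4-hydroxy-7-methyl-3-methylideneoct-6-en-1-yn-1-yl]-2-methoxy-3-methylcyclobut-2-en-1-one F9. Carbodiimide coupling at room temperature acylates only the secondary hydroxyl with 2-[bis(2,2,2-trifluoroethoxy)phosphoryl]propanoic acid to give the phosphonate ester F10. Still–Gennari olefination with acetaldehyde (KHMDS, 18-crown-6, −78 °C, with one extra equivalent of base for the tertiary hydroxyl) should give the (Z)-2-methylbut-2-enoate-bearing cyclobutenone F11. Heating as in step 9 comes back to the route at 24.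

**Further compounds**

F1 | step 9 | tert-butyl{[(1E,4S)-1-iodo-7-methyl-3-methylideneocta-1,6-dien-4-yl]oxy}dimethylsilane | I/C=C/C(=C)[C@H](CC=C(C)C)O[Si](C)(C)C(C)(C)C
F2 | step 9 | [(1E,4S)-4-(tert-butyldimethylsilyloxy)-7-methyl-3-methylideneocta-1,6-dien-1-yl]lithium | [Li]/C=C/C(=C)[C@H](CC=C(C)C)O[Si](C)(C)C(C)(C)C
F3 | step 9 | 4-[(1E,4S)-4-(tert-butyldimethylsilyloxy)-7-methyl-3-methylideneocta-1,6-dien-1-yl]-2,3-dimethoxy-4-(trimethylsilyloxy)cyclobut-2-en-1-one | COC1=C(OC)C(O[Si](C)(C)C)(/C=C/C(=C)[C@H](CC=C(C)C)O[Si](C)(C)C(C)(C)C)C1=O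
F4 | step 9 | 4-[(1E,4S)-4-(tert-butyldimethylsilyloxy)-7-methyl-3-methylideneocta-1,6-dien-1-yl]-4-hydroxy-2-methoxy-3-methylcyclobut-2-en-1-one | COC1=C(C)C(O)(/C=C/C(=C)[C@H](CC=C(C)C)O[Si](C)(C)C(C)(C)C)C1=O
F5 | step 9 | 6-[(S)-3-(tert-butyldimethylsilyloxy)-6-methylhepta-1,5-dien-2-yl]-2-methoxy-3-methylbenzene-1,4-diol | C=C(c1cc(O)c(C)c(OC)c1O)[C@H](CC=C(C)C)O[Si](C)(C)C(C)(C)C
F6 | step 8 | 4-hydroxy-2,3-dimethoxy-4-methylcyclobut-2-en-1-one | COC1=C(OC)C(C)(O)C1=O
F7 | step 8 | 3,4,4-trimethoxy-2-methylcyclobut-2-en-1-one | COC1=C(C)C(=O)C1(OC)OC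
F8 | step 8 | tert-butyl{[(4S)-7-methyl-3-methylidene-1-[2,2,3-trimethoxy-4-methyl-1-(trimethylsilyloxy)cyclobut-3-en-1-yl]oct-6-en-1-yn-4-yl]oxy}dimethylsilane | COC1=C(C)C(O[Si](C)(C)C)(C#CC(=C)[C@H](CC=C(C)C)O[Si](C)(C)C(C)(C)C)C1(OC)OC
F9 | step 12 | 4-hydroxy-4-[(4S)-4-hydroxy-7-methyl-3-methylideneoct-6-en-1-yn-1-yl]-2-methoxy-3-methylcyclobut-2-en-1-one | COC1=C(C)C(O)(C#CC(=C)[C@H](CC=C(C)C)O)C1=O
F10 | step 12 | (4S)-1-(1-hydroxy-3-methoxy-2-methyl-4-oxocyclobut-2-en-1-yl)-7-methyl-3-methylideneoct-6-en-1-yn-4-yl 2-[bis(2,2,2-trifluoroethoxy)phosphoryl]propanoate | COC1=C(C)C(O)(C#CC(=C)[C@H](CC=C(C)C)OC(=O)C(C)P(=O)(OCC(F)(F)F)OCC(F)(F)F)C1=O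
F11 | step 12 | (4S)-1-(1-hydroxy-3-methoxy-2-methyl-4-oxocyclobut-2-en-1-yl)-7-methyl-3-methylideneoct-6-en-1-yn-4-yl (Z)-2-methylbut-2-enoate | COC1=C(C)C(O)(C#CC(=C)[C@H](CC=C(C)C)OC(=O)/C(C)=C\C)C1=O
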